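## Assumptions
- Racemic **4** can be used, because its C2 stereocentre is erased on enediol formation.
- The (S,S)-ProPhenol ligand is assumed to give the (1S,4R,5S) antipode of **7**; if the other enantiomer forms, the (R,R) ligand is used.
- The C4-OH ends up exo (anti to the other ring), which is the thermodynamic aldol outcome in the reversible annulation.
- Aminohydroxylation puts N on the alkene carbon remote from the bridgehead (C7) and OH on C6, from the convex face.

## Retrosynthetic overview
1. The target is the (E)-dec-2-enamide of a free amine, so the last steps are Cbz hydrogenolysis and amide coupling.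
2. The cis, exo amino alcohol (C7-N, C6-OH) comes from syn-aminohydroxylation of the C6=C7 alkene of an epoxy-enone bicycle, on the convex face.
3. The epoxide comes from hydroxyl-directed epoxidation of C2=C3 in a bicyclo[3.3.1]nona-2,6-dien-9-one-1,4-diol, syn to both OH groups.
4. Both rings, the C9 ketone, the C1 quaternary carbinol and the C4 carbinol come from one catalytic asymmetric Michael/aldol [3+3] α,α′-annulation (new step). Its partners are 2-hydroxycyclohex-4-en-1-one, which supplies the six-membered ring carrying the future C6/C7 alkene, and propynal, which supplies the three carbons of the second ring.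
5. The ketol comes from 1,4-cyclohexadiene (epoxidation, hydrolysis, mono-oxidation of the diol) and propynal from propargyl alcohol. The mirror symmetry of the ketol's enediol means the annulation has no regiochemical ambiguity, only an enantiochoice.

## Route

**Step 1**
Reactants: 1, 1,4-cyclohexadiene
Product: 2, 7-oxabicyclo[4.1.0]hept-3-ene (meso)
Conditions: mCPBA (0.9 equiv), NaHCO3, CH2Cl2, 0 °C
Reagents that add atoms: mCPBA, OOC(=O)c1cccc(Cl)c1 (supplies the epoxide O)
Why: Prilezhaev epoxidation of one alkene, with substoichiometric peracid to limit bis-epoxide; the product is meso and its stereochemistry is irrelevant downstream.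

**Step 2**
Reactants: 2
Product: 3, trans-cyclohex-4-ene-1,2-diol (racemic)
Conditions: cat. HClO4, THF/H2O (4:1), 25 °C
Reagents that add atoms: water, O
Why: acid-catalysed trans-diaxial epoxide hydrolysis gives the trans-diol.

**Step 3**
Reactants: 3
Product: 4, 2-hydroxycyclohex-4-en-1-one (racemic)
Conditions: [(neocuproine)Pd(OAc)]2(OTf)2 (1 mol%), O2 (1 atm), MeCN, 23 °C, stopped at partial conversion, then used immediately under N2
Reagents that add atoms: none
Why: Pd–neocuproine (Waymouth-type) catalysis oxidises a vicinal diol selectively to the α-hydroxy ketone without over-oxidation; the C2 stereocentre is labile and not needed.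

**Step 4**
Reactants: 5, propargyl alcohol
Product: 6, propynal
Conditions: activated MnO2 (10 equiv), Et2O, 0 °C, filter; use the solution at once
Reagents that add atoms: none
Why: MnO2 selectively oxidises the propargylic alcohol to the volatile ynal.

**Step 5**
Reactants: 4, 2-hydroxycyclohex-4-en-1-one; 6, propynal (1.3 equiv, syringe pump)
Product: 7, (1S,4R,5S)-1,4-dihydroxybicyclo[3.3.1]nona-2,6-dien-9-one
Conditions: (S,S)-ProPhenol (10 mol%), Et2Zn (20 mol%), 4 Å MS, THF, –20 °C, 24 h
Reagents that add atoms: none (propynal is the numbered reactant 6)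
Why: Proposed new method: the dinuclear Zn-ProPhenol catalyst converts the α-ketol of 4 into a zinc enediolate that attacks the ynal β-carbon through its carbinol carbon, giving the tertiary C1-OH and a Z-enal (E/Z equilibrates by reversible Zn-alkoxide conjugate addition). The only remaining enolisable site, C6, then closes a 6-(enolendo)-exo-trig aldol onto the Z-enal, forming the bridged ring. The catalyst pocket fixes the enediolate face, which sets C1; the bridgehead C5 is forced cis by the bicycle; and the reversible aldol funnels to the exo C4-OH. The closest known reactions are Zn-ProPhenol direct aldol/Michael of α-hydroxy ketones and enamine-catalysed Michael/aldol α,α′-annulation of cyclohexanones to bicyclo[3.3.1]nonanones.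

**Step 6**
Reactants: 7
Product: 8, (1S,2S,3S,4S,5S)-2,3-epoxy-1,4-dihydroxybicyclo[3.3.1]non-6-en-9-one
Conditions: VO(acac)2 (5 mol%), TBHP (1.5 equiv), CH2Cl2, 0 °C
Reagents that add atoms: tert-butyl hydroperoxide, CC(C)(C)OO (supplies the epoxide O)
Why: vanadium-catalysed hydroxyl-directed epoxidation (Sharpless–Michaelson) of the doubly allylic-alcohol alkene delivers O syn to the C1-OH and C4-OH, while the isolated C6=C7 alkene is untouched.

**Step 7**
Reactants: 8
Product: 9, benzyl N-[(1S,2S,3S,4S,5S,6R,7S)-2,3-epoxy-1,4,6-trihydroxy-9-oxobicyclo[3.3.1]nonan-7-yl]carbamate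
Conditions: K2OsO2(OH)4 (4 mol%), CbzNH2/t-BuOCl/NaOH (forms CbzNClNa), n-PrOH/H2O 1:1, 23 °C
Reagents that add atoms: benzyl carbamate, NC(=O)OCc1ccccc1 (supplies NHCbz); water, O (supplies OH)
Why: Sharpless-type syn-aminohydroxylation of the C6=C7 alkene occurs on the open convex face, away from the other ring, so N and O are cis and exo, with N on C7 (remote from the bridgehead and from the electron-withdrawing C9 ketone) and O on C6.

**Step 8**
Reactants: 9
Product: 10, (1S,2S,3S,4S,5S,6R,7S)-7-amino-2,3-epoxy-1,4,6-trihydroxybicyclo[3.3.1]nonan-9-one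
Conditions: H2 (1 atm), 10% Pd/C, MeOH, 23 °C
Reagents that add atoms: none
Why: hydrogenolysis of the Cbz carbamate leaves the epoxide, ketone and alcohols intact and sets no new stereocentre.

**Step 9**
Reactants: 10; 11, (E)-dec-2-enoic acid
Product: 12, target
Conditions: EDC·HCl, HOBt, DMF, 0 °C to 23 °C
Reagents that add atoms: none (the acid is numbered reactant 11)
Why: carbodiimide amide coupling acylates only the amine, leaving the hydroxyls and the epoxide untouched, and retains the (E)-enoyl geometry.

## Compound list
1 | 1,4-cyclohexadiene | C1C=CCC=C1 | starting material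
2 | 7-oxabicyclo[4.1.0]hept-3-ene (meso) | C1C=CCC2OC12 | intermediate
3 | trans-cyclohex-4-ene-1,2-diol (racemic) | O[C@@H]1CC=CC[C@H]1O | intermediate
4 | 2-hydroxycyclohex-4-en-1-one (racemic) | O=C1CC=CCC1O | intermediate
5 | propargyl alcohol | C#CCO | starting material
6 | propynal | C#CC=O | intermediate
7 | (1S,4R,5S)-1,4-dihydroxybicyclo[3.3.1]nona-2,6-dien-9-one | C1C[C@@]2(O)C(=O)[C@H]([C@H](O)C=C2)C=1 | intermediate
8 | (1S,2S,3S,4S,5S)-2,3-epoxy-1,4-dihydroxybicyclo[3.3.1]non-6-en-9-one | C1C[C@@]2(O)C(=O)[C@H]([C@H](O)[C@@H]3O[C@@H]32)C=1 | intermediate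
9 | Cbz-protected amino epoxy triol ketone | O=C(OCc1ccccc1)N[C@H]1C[C@@]2(O)C(=O)[C@H]([C@H](O)[C@@H]3O[C@@H]32)[C@H]1O | intermediate
10 | free amine (7-amino-2,3-epoxy-1,4,6-trihydroxybicyclo[3.3.1]nonan-9-one) | N[C@H]1C[C@@]2(O)C(=O)[C@H]([C@H](O)[C@@H]3O[C@@H]32)[C@H]1O | intermediate
11 | (E)-dec-2-enoic acid | CCCCCCC/C=C/C(=O)O | starting material
12 | (2E)-N-[(1S,2S,3S,4S,5S,6R,7S)-1,4,6-trihydroxy-9-oxo-2,3-epoxybicyclo[3.3.1]nonan-7-yl]dec-2-enamide | CCCCCCC/C=C/C(=O)N[C@H]1C[C@@]2(O)C(=O)[C@H]([C@H](O)[C@@H]3O[C@@H]32)[C@H]1O | target

## Totals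
- Total steps: 9, including the propynal preparation.
- Longest linear sequence: 8 steps (1 → 2 → 3 → 4 → 7 → 8 → 9 → 10 → 12).

## Three steps most likely to fail
1. **Step 5 (proposed new annulation).** Likely failures are low ee, failure of the Michael adduct to isomerise to the Z-enal, oxidation of the 1,4-diene enediolate to catechol, or the wrong C4 epimer.
   - Fallback (known chemistry, stepwise): treat 4 with TMSOTf/Et3N to make the symmetric bis-silyl enediol ether. Do a Lewis-acid Mukaiyama–Michael with propynal, isomerise E to Z (hν or I2), form the C6 silyl enol ether, and close by intramolecular Mukaiyama aldol (TiCl4) to racemic 7, which is then resolved by chiral HPLC.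
2. **Step 7 (aminohydroxylation regiochemistry and yield).**
   - Fallback (N installed by SN2 instead of syn-addition): exo-face OsO4/NMO dihydroxylation; oxidise the less hindered C7-OH (Bu2SnO/NBS); reduce with NaBH4 from the exo face to give endo C7-OH; convert with DPPA/DBU to exo C7-N3 by inversion; Staudinger reduction gives 10.
3. **Step 3 (ketol 4 is prone to over-oxidation or aromatisation to catechol).**
   - Fallback (RCM instead of diol oxidation): (±)-2-hydroxypent-4-enoic acid → TBS ether → Weinreb amide → allylMgBr gives the dienone; Grubbs-II RCM gives 2-(TBSO)cyclohex-4-enone; HF·pyridine gives 4.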